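**Retrosynthetic overview**

1. Target 9 is a (2S)-5,7-dihydroxyflavanone whose ring B carries ring D, a 2,2-dimethyl-2,3-dihydropyran-4-one fused through its ether oxygen at C4' and its ketone carbon at C5', beside a free hydroxyl at C3'. The plan rests on C5' being the only open position ortho to O4'.
2. The 3'-hydroxyl is traced back to its methyl ether and the 7-hydroxyl to its silyl ether, which leads to 7.
3. Ring D is disconnected at C5'–C(=O) and O4'–C(CH3)2. Both bonds come from the 4'-O-(3-methylbut-2-enoyl) ester 4 by photo-Fries acyl shift and oxa-Michael closure.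
4. Ester 4 comes from (S)-homoeriodictyol 1 by 7-O-silylation and 4'-O-acylation with acid chloride 3.
5. Ring order: rings A, B and C and the C2 stereocentre are bought with 1; ring D is the only ring formed, in step 3.

Key step: step 3

Assumption: commercial (S)-homoeriodictyol is the natural (2S) flavanone of high enantiomeric purity (to be confirmed on a chiral stationary phase), since no step of the route creates or corrects C2.

**Route**

Step 1
Reactants: 1 (S)-homoeriodictyol, (2S)-5,7-dihydroxy-2-(4-hydroxy-3-methoxyphenyl)chroman-4-one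
Product: 2 (2S)-7-(tert-butyldimethylsilyloxy)-5-hydroxy-2-(4-hydroxy-3-methoxyphenyl)chroman-4-one
Conditions: TBSCl (1.05 equiv), imidazole (2.2 equiv), DMF, −20 → 0 °C
Reagents that add atoms: tert-butyldimethylsilyl chloride, CC(C)(C)[Si](C)(C)Cl
Why: Regioselective silyl ether formation, in which imidazole ionises only the 7-hydroxyl (the vinylogous acid of the C4 ketone), while the 4'-hydroxyl is less acidic and crowded by the neighbouring methoxy group and the 5-hydroxyl is held in its hydrogen bond to the ketone, and the cold, weakly basic medium cannot enolise C3, so the C2 configuration is kept.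

Step 2
Reactants: 2 (2S)-7-(tert-butyldimethylsilyloxy)-5-hydroxy-2-(4-hydroxy-3-methoxyphenyl)chroman-4-one; 3 3-methylbut-2-enoyl chloride
Product: 4 4-[(2S)-7-(tert-butyldimethylsilyloxy)-5-hydroxy-4-oxochroman-2-yl]-2-methoxyphenyl 3-methylbut-2-enoate
Conditions: 3 (1.2 equiv), pyridine (3 equiv), CH2Cl2, 0 °C
Reagents that add atoms: none
Why: Nucleophilic acyl substitution (O-acylation of a phenol by an acid chloride) at the only free, unchelated hydroxyl, with pyridine chosen over a trialkylamine so that the acid chloride is not deprotonated to a vinylketene and the double bond stays conjugated.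

Step 3
Reactants: 4 4-[(2S)-7-(tert-butyldimethylsilyloxy)-5-hydroxy-4-oxochroman-2-yl]-2-methoxyphenyl 3-methylbut-2-enoate
Product: 7 (2S)-7-(tert-butyldimethylsilyloxy)-5-hydroxy-2-(8-methoxy-2,2-dimethyl-4-oxochroman-6-yl)chroman-4-one, via 6-acylcyclohexa-2,4-dienone 5 (not isolated), via ortho-hydroxyaryl enone 6 (not isolated)
Conditions: hν (254 nm, low-pressure Hg lamps, quartz), degassed MeCN (0.005 M), Ar, 20 °C; then camphorsulfonic acid (10 mol%), 20 °C, same flask
Reagents that add atoms: none
Why: Excitation of the aryl ester at 254 nm breaks the O–acyl bond, and the 3-methylbut-2-enoyl and aryloxyl radicals recombine inside the solvent cage at C5' to give dienone 5, which tautomerises to the hydrogen-bonded hydroxyaryl enone 6. This is the photo-Fries rearrangement, known for aryl 3-methylbut-2-enoates, whose ortho-hydroxyaryl enone products close to 2,2-dimethylchroman-4-ones. Ring D closes by 6-endo-trig oxa-Michael addition of the 4'-hydroxyl to the β,β-dimethyl enone, partly under the lamp and completed by the catalytic acid, which also takes any deconjugated β,γ-enone through the same tertiary cation. No stereocentre is created, because the new ring carbon bears two methyl groups and the sp3 carbon of 5 is lost on tautomerisation. The step needs C5' over every other carbon: attack at C3' (methoxy) or at C1' (para, bearing C2) gives dienones that cannot aromatise and fall back to the radical pair, and the cage keeps the acyl radical away from ring A. C2 should be safe because no base is present and the excited 5-hydroxy-4-keto unit of ring A relaxes by intramolecular proton transfer instead of opening ring C.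

Step 4
Reactants: 7 (2S)-7-(tert-butyldimethylsilyloxy)-5-hydroxy-2-(8-methoxy-2,2-dimethyl-4-oxochroman-6-yl)chroman-4-one
Product: 8 (2S)-5,7-dihydroxy-2-(8-methoxy-2,2-dimethyl-4-oxochroman-6-yl)chroman-4-one
Conditions: Bu4NF (1.1 equiv), AcOH (1.5 equiv), THF, 0 °C
Reagents that add atoms: none
Why: Fluoride-induced desilylation driven by the strength of the Si–F bond, run before the ether cleavage because an aryl silyl ether is not reliably inert to BBr3, with acetic acid present to protonate the 7-phenoxide at once so that neither ring C nor ring D can open by base-induced retro-oxa-Michael reaction.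

Step 5
Reactants: 8 (2S)-5,7-dihydroxy-2-(8-methoxy-2,2-dimethyl-4-oxochroman-6-yl)chroman-4-one
Product: 9 (2S)-5,7-dihydroxy-2-(8-hydroxy-2,2-dimethyl-4-oxochroman-6-yl)chroman-4-one
Conditions: BBr3 (6 equiv), CH2Cl2, −78 → 0 °C; then H2O, 0 °C
Reagents that add atoms: none
Why: Lewis acid-mediated cleavage of an aryl methyl ether (BBr3 demethylation), in which bromide attacks the unhindered methyl group of the boron-complexed 3'-ether by SN2, while the C2–O bond of ring C is not expected to ionise because ring B carries the boron-complexed acyl group, and ring D, should its tertiary ether open, closes again on the acidic aqueous work-up.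

**Compound list**

1 | (S)-homoeriodictyol, (2S)-5,7-dihydroxy-2-(4-hydroxy-3-methoxyphenyl)chroman-4-one | COc1cc([C@@H]2CC(=O)c3c(O)cc(O)cc3O2)ccc1O | starting material
2 | (2S)-7-(tert-butyldimethylsilyloxy)-5-hydroxy-2-(4-hydroxy-3-methoxyphenyl)chroman-4-one | COc1cc([C@@H]2CC(=O)c3c(O)cc(O[Si](C)(C)C(C)(C)C)cc3O2)ccc1O | intermediate
3 | 3-methylbut-2-enoyl chloride | CC(C)=CC(Cl)=O | starting material
4 | 4-[(2S)-7-(tert-butyldimethylsilyloxy)-5-hydroxy-4-oxochroman-2-yl]-2-methoxyphenyl 3-methylbut-2-enoate | CC(C)=CC(=O)Oc1ccc([C@@H]2CC(=O)c3c(O)cc(O[Si](C)(C)C(C)(C)C)cc3O2)cc1OC | intermediate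
5 | (2S)-7-(tert-butyldimethylsilyloxy)-5-hydroxy-2-[5-methoxy-3-(3-methylbut-2-enoyl)-4-oxocyclohexa-1,5-dien-1-yl]chroman-4-one, transient keto tautomer, both epimers at the acyl-bearing carbon | CC(C)=CC(=O)C1C=C([C@@H]2CC(=O)c3c(O)cc(O[Si](C)(C)C(C)(C)C)cc3O2)C=C(OC)C1=O | intermediate (not isolated)
6 | (2S)-7-(tert-butyldimethylsilyloxy)-5-hydroxy-2-[4-hydroxy-3-methoxy-5-(3-methylbut-2-enoyl)phenyl]chroman-4-one | CC(C)=CC(=O)c1cc([C@@H]2CC(=O)c3c(O)cc(O[Si](C)(C)C(C)(C)C)cc3O2)cc(OC)c1O | intermediate (not isolated)
7 | (2S)-7-(tert-butyldimethylsilyloxy)-5-hydroxy-2-(8-methoxy-2,2-dimethyl-4-oxochroman-6-yl)chroman-4-one | CC1(C)CC(=O)c2cc([C@@H]3CC(=O)c4c(O)cc(O[Si](C)(C)C(C)(C)C)cc4O3)cc(OC)c2O1 | intermediate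
8 | (2S)-5,7-dihydroxy-2-(8-methoxy-2,2-dimethyl-4-oxochroman-6-yl)chroman-4-one | CC1(C)CC(=O)c2cc([C@@H]3CC(=O)c4c(O)cc(O)cc4O3)cc(OC)c2O1 | intermediate
9 | (2S)-5,7-dihydroxy-2-(8-hydroxy-2,2-dimethyl-4-oxochroman-6-yl)chroman-4-one | CC1(C)CC(=O)c2cc([C@@H]3CC(=O)c4c(O)cc(O)cc4O3)cc(O)c2O1 | target

**Step count**

Total steps: 5
Longest linear sequence: 5 steps (1 → 2 → 4 → 7 → 8 → 9)

**Steps most likely to fail**

Step 3 (key step). Much of the 254 nm light is taken up by the ring A hydroxy ketone and returned as heat, and the excited ester may pass its energy to ring A before the O–acyl bond breaks. Radical pairs that leave the cage return phenol 2, and the hydroxy ketone products screen the lamp, so conversion may stall. Recovered 4 and 2 can re-enter at steps 3 and 2. The fallback builds ring D on ring B by a thermal, oxygen-tethered sequence that sets out from phenol 2 and comes back at 7. Phenol 2 is O-alkylated at the 4'-hydroxyl with 3-chloro-3-methylbut-1-yne (CuCl2 catalytic, DBU, MeCN, 0 °C, short reaction time) to give the 1,1-dimethylpropargyl ether F1. Heating F1 in xylene at about 135 °C should take it through aromatic propargyl Claisen rearrangement to C5' (C3' is blocked by the methoxy group), 1,5-hydrogen shift and oxa-6π ring closure to the 2,2-dimethyl-2H-chromene F2. Mukaiyama hydration (Co(acac)2 catalytic, PhSiH3, O2, THF, 20 °C) places the hydroxyl on the benzylic carbon through the benzylic radical and gives the chroman-4-ol F3 as both carbinol epimers. Dess–Martin periodinane in CH2Cl2 then oxidises F3 to 7.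

Step 5. The boron Lewis acid may open ring C at the benzylic C2–O bond and let it close again without memory of configuration, or open ring D at its tertiary ether carbon, and the boron-bound polyphenol may precipitate before the ether is cleaved. The fallback reverses the order of the two deprotections and changes the cleaving nucleophile; it sets out from silyl ether 7 and comes back at 9. BCl3 with Bu4NI in CH2Cl2 at −78 → 0 °C lets external iodide attack the methyl group of the complexed ether, and the weaker Lewis acid and the lipophilic silyl ether keep the substrate in solution at low temperature. This should give (2S)-7-(tert-butyldimethylsilyloxy)-5-hydroxy-2-(8-hydroxy-2,2-dimethyl-4-oxochroman-6-yl)chroman-4-one F4. Buffered Bu4NF/AcOH in THF at 0 °C, as in step 4, then gives 9; any silyl ether already lost in the first operation is of no consequence. The enantiomeric purity of 9 is to be checked on a chiral stationary phase in either case.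

Step 1. Both the 7- and the 4'-hydroxyl may be silylated, or the silyl group may move between them, so that the later acylation is not confined to O4'. The fallback differentiates the two phenols by selective removal instead of selective introduction; it sets out from 1 and comes back at 4. Flavanone 1 is acylated at both hydroxyls with chloride 3 (2.3 equiv, pyridine, CH2Cl2, 0 °C) to give (S)-homoeriodictyol 7,4'-bis(3-methylbut-2-enoate) F5. The 7-ester is the acyl derivative of the most acidic phenol and therefore the better acyl donor, so imidazole in MeOH–THF at 0 → 20 °C should remove it selectively and give (S)-homoeriodictyol 4'-(3-methylbut-2-enoate) F6. Silylation of the only free, unchelated hydroxyl of F6 (TBSCl, imidazole, CH2Cl2, 0 °C) gives 4.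

**Further compounds**

F1 | step 3 | (2S)-7-(tert-butyldimethylsilyloxy)-5-hydroxy-2-[3-methoxy-4-(2-methylbut-3-yn-2-yloxy)phenyl]chroman-4-one | C#CC(C)(C)Oc1ccc([C@@H]2CC(=O)c3c(O)cc(O[Si](C)(C)C(C)(C)C)cc3O2)cc1OC
F2 | step 3 | (2S)-7-(tert-butyldimethylsilyloxy)-5-hydroxy-2-(8-methoxy-2,2-dimethyl-2H-chromen-6-yl)chroman-4-one | CC1(C)C=Cc2cc([C@@H]3CC(=O)c4c(O)cc(O[Si](C)(C)C(C)(C)C)cc4O3)cc(OC)c2O1
F3 | step 3 | (2S)-7-(tert-butyldimethylsilyloxy)-5-hydroxy-2-(4-hydroxy-8-methoxy-2,2-dimethylchroman-6-yl)chroman-4-one, both carbinol epimers | CC1(C)CC(O)c2cc([C@@H]3CC(=O)c4c(O)cc(O[Si](C)(C)C(C)(C)C)cc4O3)cc(OC)c2O1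
F4 | step 5 | (2S)-7-(tert-butyldimethylsilyloxy)-5-hydroxy-2-(8-hydroxy-2,2-dimethyl-4-oxochroman-6-yl)chroman-4-one | CC1(C)CC(=O)c2cc([C@@H]3CC(=O)c4c(O)cc(O[Si](C)(C)C(C)(C)C)cc4O3)cc(O)c2O1
F5 | step 1 | (S)-homoeriodictyol 7,4'-bis(3-methylbut-2-enoate) | CC(C)=CC(=O)Oc1ccc([C@@H]2CC(=O)c3c(O)cc(OC(=O)C=C(C)C)cc3O2)cc1OC
F6 | step 1 | (S)-homoeriodictyol 4'-(3-methylbut-2-enoate) | CC(C)=CC(=O)Oc1ccc([C@@H]2CC(=O)c3c(O)cc(O)cc3O2)cc1OC
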